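**Retrosynthetic overview**
1. Target 14 ⇒ Wittig methylenation of the (R)-α-hydroxy methyl ketone 13; the C=CH2 is made last and the stereocentre is already in place.
2. 13 ⇒ hydroxyacetone 11 (as a chiral enamine) plus the A-ring methylene o-quinone methide 12, released from sulfone 10. This is the asymmetric C–C bond formation and sets the only stereocentre.
3. 10 ⇒ heterodimer 8, by aminomethylation and sulfinate exchange at the last free ring carbon.
4. 8 ⇒ B-ring Mannich base 6 (o-quinone methide 7) plus butyrylphloroglucinol 2, forming the methylene bridge.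
5. 2 ⇐ phloroglucinol 1; 6 ⇐ 2-methylphloroglucinol 3 (acetylation, para-O-methylation, Mannich). No ring is formed; both benzene rings are bought.

Assumption: small reagents (butyric acid, acetic acid, dimethyl sulfate, bis(dimethylamino)methane, sodium p-toluenesulfinate, the Wittig salt) are given under "Reagents that add atoms" and not numbered, and the D-proline-derived pyrrolidine–thiourea catalyst is bought or made separately and not counted.

**Step 1**
Reactants: 1 phloroglucinol
Product: 2 1-(2,4,6-trihydroxyphenyl)butan-1-one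
Conditions: n-PrCO2H (1.1 equiv), BF3·OEt2 (solvent), 90 °C; aq. NaOAc work-up
Reagents that add atoms: butyric acid, CCCC(=O)O
Why: BF3-mediated Friedel–Crafts C-acylation of the symmetrical triol stops at the mono-ketone because the chelated product is deactivated.

**Step 2**
Reactants: 3 2-methylphloroglucinol
Product: 4 1-(2,4,6-trihydroxy-3-methylphenyl)ethan-1-one
Conditions: AcOH (1.1 equiv), BF3·OEt2 (solvent), 90 °C; aq. NaOAc work-up
Reagents that add atoms: acetic acid, CC(=O)O
Why: The same Friedel–Crafts C-acylation, and the two free ring positions of 3 are equivalent, so a single mono-ketone forms.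

**Step 3**
Reactants: 4 1-(2,4,6-trihydroxy-3-methylphenyl)ethan-1-one
Product: 5 1-(2,6-dihydroxy-4-methoxy-3-methylphenyl)ethan-1-one
Conditions: Me2SO4 (1.05 equiv), K2CO3 (1.1 equiv), acetone, reflux
Reagents that add atoms: dimethyl sulfate, COS(=O)(=O)OC
Why: Williamson O-methylation selects the OH para to the acetyl group, which is the most acidic and the only one not hydrogen-bonded to the ketone (aspidinol-type partial methylation).

**Step 4**
Reactants: 5 1-(2,6-dihydroxy-4-methoxy-3-methylphenyl)ethan-1-one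
Product: 6 1-{3-[(dimethylamino)methyl]-2,6-dihydroxy-4-methoxy-5-methylphenyl}ethan-1-one
Conditions: Me2NCH2NMe2 (1.2 equiv), CH2Cl2, rt
Reagents that add atoms: bis(dimethylamino)methane, CN(C)CN(C)C
Why: Phenolic Mannich reaction at the only free ring carbon, which is ortho and para to OH groups.

**Step 5**
Reactants: 6 1-{3-[(dimethylamino)methyl]-2,6-dihydroxy-4-methoxy-5-methylphenyl}ethan-1-one; 2 1-(2,4,6-trihydroxyphenyl)butan-1-one (3 equiv)
Product: 8 1-{3-[(3-acetyl-2,4-dihydroxy-6-methoxy-5-methylphenyl)methyl]-2,4,6-trihydroxyphenyl}butan-1-one, via B-ring o-quinone methide 7 (not isolated)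
Conditions: 1,4-dioxane, 90 °C, N2 sweep
Reagents that add atoms: none
Why: Thermal retro-Mannich loss of dimethylamine gives o-quinone methide 7, which is trapped by Michael-type (Friedel–Crafts) C-alkylation of the phloroglucinol 2, and the excess of 2 suppresses double alkylation.

**Step 6**
Reactants: 8 1-{3-[(3-acetyl-2,4-dihydroxy-6-methoxy-5-methylphenyl)methyl]-2,4,6-trihydroxyphenyl}butan-1-one
Product: 10 1-{3-[(3-acetyl-2,4-dihydroxy-6-methoxy-5-methylphenyl)methyl]-2,4,6-trihydroxy-5-[(4-methylbenzenesulfonyl)methyl]phenyl}butan-1-one, via Mannich base 9 (not isolated)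
Conditions: Me2NCH2NMe2 (1.2 equiv), CH2Cl2, rt; evaporate; TolSO2Na (3 equiv), AcOH–DMF 1:4, 60 °C
Reagents that add atoms: bis(dimethylamino)methane, CN(C)CN(C)C; sodium p-toluenesulfinate, Cc1ccc(cc1)S(=O)[O-].[Na+]
Why: Mannich reaction at the last free ring carbon, then gramine-type elimination–addition exchange of the amine by sulfinate, gives a bench-stable quinone methide precursor that later liberates no achiral amine.

**Step 7**
Reactants: 10 the sulfone from step 6; 11 hydroxyacetone (10 equiv)
Product: 13 1-{3-[(3-acetyl-2,4-dihydroxy-6-methoxy-5-methylphenyl)methyl]-2,4,6-trihydroxy-5-[(2R)-2-hydroxy-3-oxobutyl]phenyl}butan-1-one (in equilibrium with its chromanol hemiketal), via A-ring o-quinone methide 12 (not isolated)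
Conditions: 1-[3,5-bis(trifluoromethyl)phenyl]-3-{[(2R)-pyrrolidin-2-yl]methyl}thiourea (20 mol %), NaHCO3 (1.2 equiv), CHCl3–THF 4:1, 0 °C → rt
Reagents that add atoms: none
Why: Proposed new method: base releases the methylene o-quinone methide 12 (E1cB loss of sulfinate), whose C=O oxygen the catalyst thiourea binds just as it binds a nitro group (O=C–C=CH2 and O–N=C–C=C put the electrophilic carbon at the same distance), while the pyrrolidine forms the (E)-enamine of hydroxyacetone at the hydroxylated carbon, so the CH2 is delivered to the Re face of that carbon and gives the (R)-α-hydroxy ketone, the mirror image of the (S) α-centres that L-proline-derived catalysts give in ketone–nitroalkene Michael additions and hydroxyacetone aldol reactions; the closest known reaction types are enamine-catalysed Michael additions of hydroxyacetone to nitroalkenes and aminocatalytic additions of aldehydes or cyclic ketones to substituted o-quinone methides from 2-(tosylalkyl)phenols, none of which uses an unsubstituted methylene quinone methide of an acylphloroglucinol or sets the stereocentre only on the α-hydroxy donor carbon.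

**Step 8**
Reactants: 13 the (R)-α-hydroxy ketone from step 7
Product: 14 1-{3-[(3-acetyl-2,4-dihydroxy-6-methoxy-5-methylphenyl)methyl]-2,4,6-trihydroxy-5-[(2R)-2-hydroxy-3-methylbut-3-en-1-yl]phenyl}butan-1-one (target, CNP0388971.1)
Conditions: Ph3PCH3Br (10 equiv), KOtBu (9.5 equiv), THF–DMSO 4:1, 0 °C → rt; aq. NH4Cl
Reagents that add atoms: methylenetriphenylphosphorane, C=P(c1ccccc1)(c1ccccc1)c1ccccc1, made in the flask from methyltriphenylphosphonium bromide, C[P+](c1ccccc1)(c1ccccc1)c1ccccc1.[Br-]
Why: Wittig methylenation takes the aliphatic methyl ketone only, because the two aryl ketones are flanked by two ortho substituents and conjugated to phenoxides under the excess ylide, and the C–O stereocentre is not touched, so it stays (R).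

**Compound list**
1 | phloroglucinol (benzene-1,3,5-triol) | Oc1cc(O)cc(O)c1 | starting material
2 | 1-(2,4,6-trihydroxyphenyl)butan-1-one | CCCC(=O)c1c(O)cc(O)cc1O | intermediate
3 | 2-methylphloroglucinol (2-methylbenzene-1,3,5-triol) | Cc1c(O)cc(O)cc1O | starting material
4 | 1-(2,4,6-trihydroxy-3-methylphenyl)ethan-1-one | CC(=O)c1c(O)cc(O)c(C)c1O | intermediate
5 | 1-(2,6-dihydroxy-4-methoxy-3-methylphenyl)ethan-1-one | CC(=O)c1c(O)cc(OC)c(C)c1O | intermediate
6 | 1-{3-[(dimethylamino)methyl]-2,6-dihydroxy-4-methoxy-5-methylphenyl}ethan-1-one | CC(=O)c1c(O)c(CN(C)C)c(OC)c(C)c1O | intermediate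
7 | 2-acetyl-3-hydroxy-5-methoxy-4-methyl-6-methylidenecyclohexa-2,4-dien-1-one (B-ring o-quinone methide) | C=C1C(=O)C(C(C)=O)=C(O)C(C)=C1OC | intermediate
8 | 1-{3-[(3-acetyl-2,4-dihydroxy-6-methoxy-5-methylphenyl)methyl]-2,4,6-trihydroxyphenyl}butan-1-one | CCCC(=O)c1c(O)cc(O)c(Cc2c(O)c(C(C)=O)c(O)c(C)c2OC)c1O | intermediate
9 | 1-{3-[(3-acetyl-2,4-dihydroxy-6-methoxy-5-methylphenyl)methyl]-5-[(dimethylamino)methyl]-2,4,6-trihydroxyphenyl}butan-1-one | CCCC(=O)c1c(O)c(CN(C)C)c(O)c(Cc2c(O)c(C(C)=O)c(O)c(C)c2OC)c1O | intermediate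
10 | 1-{3-[(3-acetyl-2,4-dihydroxy-6-methoxy-5-methylphenyl)methyl]-2,4,6-trihydroxy-5-[(4-methylbenzenesulfonyl)methyl]phenyl}butan-1-one | CCCC(=O)c1c(O)c(CS(=O)(=O)c2ccc(C)cc2)c(O)c(Cc2c(O)c(C(C)=O)c(O)c(C)c2OC)c1O | intermediate
11 | hydroxyacetone (1-hydroxypropan-2-one) | CC(=O)CO | starting material
12 | 4-[(3-acetyl-2,4-dihydroxy-6-methoxy-5-methylphenyl)methyl]-2-butanoyl-3,5-dihydroxy-6-methylidenecyclohexa-2,4-dien-1-one (A-ring o-quinone methide) | C=C1C(=O)C(C(=O)CCC)=C(O)C(Cc2c(O)c(C(C)=O)c(O)c(C)c2OC)=C1O | intermediate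
13 | 1-{3-[(3-acetyl-2,4-dihydroxy-6-methoxy-5-methylphenyl)methyl]-2,4,6-trihydroxy-5-[(2R)-2-hydroxy-3-oxobutyl]phenyl}butan-1-one | CC(=O)[C@H](O)Cc1c(O)c(Cc2c(O)c(C(C)=O)c(O)c(C)c2OC)c(O)c(C(=O)CCC)c1O | intermediate
14 | 1-{3-[(3-acetyl-2,4-dihydroxy-6-methoxy-5-methylphenyl)methyl]-2,4,6-trihydroxy-5-[(2R)-2-hydroxy-3-methylbut-3-en-1-yl]phenyl}butan-1-one | C=C(C)[C@H](O)Cc1c(O)c(Cc2c(O)c(C(C)=O)c(O)c(C)c2OC)c(O)c(C(=O)CCC)c1O | target

**Totals**
Total step count: 8. Longest linear sequence: 7 (steps 2–8, from 3).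

**Three steps most likely to fail**

Step 7 (the proposed new step). Risks: the catalyst pyrrolidine or the OH of hydroxyacetone may add to quinone methide 12; the ee may be modest because 12 is very reactive. The absolute sense rests on an analogy and must be confirmed (Mosher ester or HPLC); if it is reversed, the L-proline-derived enantiomer of the catalyst is used. Fallback with known chemistry, setting out from 8: C-prenylation with prenyl bromide and DBU in THF at 0 °C gives 1-{3-[(3-acetyl-2,4-dihydroxy-6-methoxy-5-methylphenyl)methyl]-2,4,6-trihydroxy-5-(3-methylbut-2-en-1-yl)phenyl}butan-1-one F1. Acetylation (Ac2O, pyridine, DMAP) gives its pentaacetate F2, so that no ortho-phenol can open the epoxide. Shi epoxidation (D-fructose-derived ketone, Oxone, buffered MeCN–dimethoxymethane, 0 °C) gives the (R)-epoxide pentaacetate F3. Isomerisation with TMSOTf/DBU in toluene (−78 → 0 °C) gives the (R)-allylic trimethylsilyl ether pentaacetate F4. K2CO3 in MeOH removes the acetates and the silyl group and comes back to the route at 14.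

Step 8. Risks: six acidic OH groups consume ylide and give a poorly soluble polyanion, and the strongly basic medium may epimerise the α-hydroxy ketone. Fallback, setting out from 13: addition of Me3SiCH2MgCl/CeCl3 (excess, THF, −78 °C), a non-basic organocerium reagent, gives the β-hydroxysilane 1-{3-[(3-acetyl-2,4-dihydroxy-6-methoxy-5-methylphenyl)methyl]-5-[(2R)-2,3-dihydroxy-3-methyl-4-(trimethylsilyl)butyl]-2,4,6-trihydroxyphenyl}butan-1-one F5 (both C3 epimers). Peterson elimination with KOtBu in THF comes back to the route at 14.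

Step 6. Risks: the amine-for-sulfinate exchange may be slow, or the methylene bridge may scramble on warming in acid. Fallback, setting out from 8: the Mannich base 9 is isolated and quaternised with MeI in MeCN at 0 °C to give {3-[(3-acetyl-2,4-dihydroxy-6-methoxy-5-methylphenyl)methyl]-5-butanoyl-2,4,6-trihydroxyphenyl}-N,N,N-trimethylmethanaminium iodide F6. With NaHCO3 under the step 7 conditions it loses trimethylamine, which cannot form an enamine, and comes back to the route at 12.

**Further compounds**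
F1 | step 7 | 1-{3-[(3-acetyl-2,4-dihydroxy-6-methoxy-5-methylphenyl)methyl]-2,4,6-trihydroxy-5-(3-methylbut-2-en-1-yl)phenyl}butan-1-one | CC(C)=CCc1c(O)c(Cc2c(O)c(C(C)=O)c(O)c(C)c2OC)c(O)c(C(=O)CCC)c1O
F2 | step 7 | pentaacetate of F1 (all five phenols acetylated) | CC(C)=CCc1c(OC(C)=O)c(Cc2c(OC(C)=O)c(C(C)=O)c(OC(C)=O)c(C)c2OC)c(OC(C)=O)c(C(=O)CCC)c1OC(C)=O
F3 | step 7 | pentaacetate bearing a [(2R)-3,3-dimethyloxiran-2-yl]methyl side chain | CC1(C)O[C@@H]1Cc1c(OC(C)=O)c(Cc2c(OC(C)=O)c(C(C)=O)c(OC(C)=O)c(C)c2OC)c(OC(C)=O)c(C(=O)CCC)c1OC(C)=O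
F4 | step 7 | pentaacetate bearing a (2R)-3-methyl-2-(trimethylsilyloxy)but-3-en-1-yl side chain | C=C(C)[C@H](O[Si](C)(C)C)Cc1c(OC(C)=O)c(Cc2c(OC(C)=O)c(C(C)=O)c(OC(C)=O)c(C)c2OC)c(OC(C)=O)c(C(=O)CCC)c1OC(C)=O
F5 | step 8 | 1-{3-[(3-acetyl-2,4-dihydroxy-6-methoxy-5-methylphenyl)methyl]-5-[(2R)-2,3-dihydroxy-3-methyl-4-(trimethylsilyl)butyl]-2,4,6-trihydroxyphenyl}butan-1-one (C3 epimers) | CC(O)(C[Si](C)(C)C)[C@H](O)Cc1c(O)c(Cc2c(O)c(C(C)=O)c(O)c(C)c2OC)c(O)c(C(=O)CCC)c1O
F6 | step 6 | {3-[(3-acetyl-2,4-dihydroxy-6-methoxy-5-methylphenyl)methyl]-5-butanoyl-2,4,6-trihydroxyphenyl}-N,N,N-trimethylmethanaminium iodide | CCCC(=O)c1c(O)c(C[N+](C)(C)C)c(O)c(Cc2c(O)c(C(C)=O)c(O)c(C)c2OC)c1O.[I-]
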